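**Strategy.** Ring B (C5–C10, labdane numbering) carries the C6 oxygen and the C8 tertiary methyl carbinol in a 1,3-relationship across the C7 methylene, the β-hydroxy ketone pattern left by an intramolecular aldol addition. The route therefore rests on forming C7–C8 by adding the methyl enolate of a C5 acetyl group to the ketone of a C9 acetyl group. This single operation closes ring B of the cis-decalin, places the C6 carbonyl and sets the C8 carbinol. The precursor is a 1,3,3-trimethylcyclohexane with cis-disposed acetyl (C5) and 1-acetyl-3-(2-methyl-1,3-dioxolan-2-yl)propyl (C10) groups; its C9–C10 bond comes from an Ireland–Claisen rearrangement and both acetyl groups are grown together.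

Key step: step 11

Remarks. Positions are given in labdane numbering (ring A: C1–C5, C10; ring B: C5–C10; side chain C11–C16; C17 on C8; C20 on C10). Racemates are written with both enantiomers in the SMILES. The enantiomer of 1-phenylethylamine that gives the less soluble salt with the (2S,1'S)-acid is assigned by a test crystallisation.

**Step 1**
Reactants: 1 β-cyclocitral
Product: 2 β-cyclogeraniol, (2,6,6-trimethylcyclohex-1-en-1-yl)methanol
Conditions: NaBH4, MeOH, 0 °C
Reagents that add atoms: none
Why: Borohydride 1,2-reduction of the hindered enal should give the primary allylic alcohol and leave the tetrasubstituted alkene alone.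

**Step 2**
Reactants: 3 5-oxohexanoic acid
Product: 5 4-(2-methyl-1,3-dioxolan-2-yl)butanoic acid, via hydroxyethyl ester 4 (not isolated)
Conditions: HOCH2CH2OH, TsOH (cat.), toluene, reflux, water separator; then NaOH, MeOH/H2O, rt; cold 1 M HCl to pH 4
Reagents that add atoms: ethylene glycol, OCCO; sodium hydroxide, [Na+].[OH-]
Why: Acid-catalysed ketalisation with azeotropic water removal protects the C13 ketone (the acid is esterified by glycol in passing), and saponification then frees the acid while the base-stable dioxolane stays.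

**Step 3**
Reactants: 2 β-cyclogeraniol; 5 4-(2-methyl-1,3-dioxolan-2-yl)butanoic acid
Product: 6 (2,6,6-trimethylcyclohex-1-en-1-yl)methyl 4-(2-methyl-1,3-dioxolan-2-yl)butanoate
Conditions: DCC, DMAP (cat.), CH2Cl2, 0 °C → rt
Reagents that add atoms: none
Why: Steglich esterification (carbodiimide activation, DMAP acyl transfer) should couple the primary allylic alcohol under neutral conditions that spare the ketal and the ionisable allylic system.

**Step 4**
Reactants: 6 β-cyclogeranyl ester
Product: 9 rac-(2S)-4-(2-methyl-1,3-dioxolan-2-yl)-2-[(1S)-1,3,3-trimethyl-2-methylidenecyclohexyl]butanoic acid, via silyl ketene acetal 7 (not isolated), via silyl ester 8 (not isolated)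
Conditions: LiN(iPr)2, THF–HMPA, −78 °C; t-BuMe2SiCl; −78 → 65 °C; then 1 M NaOH, THF/MeOH, rt; cold 1 M HCl to pH 4
Reagents that add atoms: none
Why: Ireland–Claisen rearrangement: enolisation in THF–HMPA should give the (Z)-ketene acetal (C11 cis to OSi), whose chair transition state (side chain pseudo-equatorial, ring methyl pseudo-axial) forms the C9–C10 bond, sets quaternary C10 and tertiary C9 in the (2S*,1'S*) relative sense and moves the alkene to the exocyclic C5=C6 position.

**Step 5**
Reactants: 9 racemic acid
Product: 10 1-phenylethylammonium (2S)-4-(2-methyl-1,3-dioxolan-2-yl)-2-[(1S)-1,3,3-trimethyl-2-methylidenecyclohexyl]butanoate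
Conditions: 1-phenylethylamine (one enantiomer, that which crystallises the (2S,1'S)-acid), EtOAc/hexane, crystallisation, recrystallisation to constant rotation
Reagents that add atoms: 1-phenylethylamine, CC(N)c1ccccc1
Why: Classical resolution: the enantiomeric acids form diastereomeric salts of different solubility with the enantiopure amine, and the less soluble one is collected.

**Step 6**
Reactants: 10 ammonium salt
Product: 12 (2S)-4-(2-methyl-1,3-dioxolan-2-yl)-2-[(1S)-1,3,3-trimethyl-2-methylidenecyclohexyl]butan-1-ol, via free acid 11 (not isolated)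
Conditions: 10% aq. citric acid/EtOAc, 0 °C; then LiAlH4, THF, 0 °C → rt
Reagents that add atoms: none
Why: Citric acid frees the acid without harming the ketal, and LiAlH4 reduces the carboxylic acid to the primary alcohol without touching the hindered 1,1-disubstituted alkene or the stereocentres.

**Step 7**
Reactants: 12 homoallylic-type alcohol
Product: 14 (2S)-2-[(1S,2S)-2-(hydroxymethyl)-1,3,3-trimethylcyclohexyl]-4-(2-methyl-1,3-dioxolan-2-yl)butan-1-ol, via bis(9-BBN) adduct 13 (not isolated)
Conditions: 9-borabicyclo[3.3.1]nonane (9-BBN, 3 equiv), THF, 0 → 65 °C; then NaOH, H2O2, 0 °C → rt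
Reagents that add atoms: hydrogen peroxide, OO
Why: Hydroboration–oxidation: boron goes to the exocyclic CH2 and H to C5 in a syn addition expected from the face opposite the branched C9 substituent (made bulkier as its O–BBN borinate), which in the reactive chair stands axial while the small C10 methyl takes the in-plane position beside =CH2 (least 1,3-allylic strain), so C5–H should end cis to the C10 methyl and the CH2OH arm cis to the C9 branch (5S).

**Step 8**
Reactants: 14 diol
Product: 15 (2S)-2-[(1S,2S)-2-formyl-1,3,3-trimethylcyclohexyl]-4-(2-methyl-1,3-dioxolan-2-yl)butanal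
Conditions: (COCl)2, DMSO, CH2Cl2, −78 °C; iPr2NEt, −78 → −30 °C; pH 7 buffer
Reagents that add atoms: none
Why: Swern oxidation activates both hydroxyls before base is added, so the dialdehyde should form without lactol or lactone formation, and the hindered amine with a cold buffered quench protects the α-centres C5 and C9.

**Step 9**
Reactants: 15 dialdehyde
Product: 16 (3S)-3-[(1S,2S)-2-(1-hydroxyethyl)-1,3,3-trimethylcyclohexyl]-5-(2-methyl-1,3-dioxolan-2-yl)pentan-2-ol (mixture of carbinol epimers)
Conditions: MeMgBr (excess), THF, −78 → 0 °C; aq. NH4Cl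
Reagents that add atoms: methylmagnesium bromide, C[Mg]Br
Why: Grignard addition to both aldehydes supplies C7 and C17; the new carbinol centres form as mixtures, which does not matter because both are oxidised next.

**Step 10**
Reactants: 16 bis-carbinol
Product: 17 (3S)-3-[(1S,2S)-2-acetyl-1,3,3-trimethylcyclohexyl]-5-(2-methyl-1,3-dioxolan-2-yl)pentan-2-one (cis-1,5-diketone)
Conditions: Dess–Martin periodinane, NaHCO3, CH2Cl2, 0 °C → rt
Reagents that add atoms: none
Why: Dess–Martin oxidation under buffered, non-basic conditions should convert both secondary alcohols into methyl ketones without enolising C5 or C9.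

**Step 11**
Reactants: 17 cis-1,5-diketone
Product: 19 (3S,4S,4aS,8aS)-3-hydroxy-3,4a,8,8-tetramethyl-4-[2-(2-methyl-1,3-dioxolan-2-yl)ethyl]octahydronaphthalen-1(2H)-one (cis-decalin 8-hydroxy-6-ketone), via lithium enolate 18 (not isolated)
Conditions: LiN(SiMe3)2 (1.05 equiv), THF, −78 → −40 °C; AcOH/THF quench at −78 °C
Reagents that add atoms: none
Why: LiN(SiMe3)2 removes a methyl proton kinetically and reversibly, and the C7 enolate of the C5 acetyl group adds to the C8 carbonyl (intramolecular ketone–ketone aldol addition, the ring-forming event of a Robinson annulation stopped at the ketol), closing ring B in a 6-(enolendo)-exo-trig mode. The enolate of the other acetyl group (C17) would have to attack the C6 carbonyl, which is buried between the quaternary C4 and C10, so it should revert by proton transfer and the material drain through the C7 enolate. C8 is set in a chair transition state built on the ring A chair that keeps the C9 branch equatorial and the C5 acyl group axial: ring carbon C1 is then axial on the new ring, the C8 methyl avoids the 1,3-diaxial contact with it and goes equatorial, and oxygen ends axial, that is OH trans to the C9 side chain and methyl cis to the C10 methyl (8S). C5 and C9 should keep their configuration because both are tertiary, flanked by quaternary carbon and not deprotonated at −78 °C; one equivalent of base and a cold acidic quench guard against retro-aldol and loss of water.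

**Step 12**
Reactants: 19 ketol
Product: 21 4-[(1S,2S,4S,4aS,8aR)-2,4-dihydroxy-2,5,5,8a-tetramethyldecahydronaphthalen-1-yl]butan-2-one, via diol ketal 20 (not isolated)
Conditions: Me4NBH(OAc)3, MeCN–AcOH, −30 → 0 °C; then 1 M aq. HCl, THF, rt
Reagents that add atoms: water, O
Why: Saksena–Evans hydroxyl-directed reduction: the axial tertiary C8 hydroxyl binds the triacetoxyborohydride and delivers hydride to the same face of the C6 ketone, giving the 6,8-anti diol with an equatorial 6-OH (6S), after which aqueous acid hydrolyses the dioxolane.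

**Step 13**
Reactants: 21 keto diol
Product: 22 (1S,3S,4S,4aR,8aS)-3-hydroxy-3,4a,8,8-tetramethyl-4-(3-oxobutyl)decahydronaphthalen-1-yl acetate
Conditions: Ac2O, DMAP (cat.), pyridine, 0 °C → rt
Reagents that add atoms: acetic anhydride, CC(=O)OC(C)=O
Why: DMAP-catalysed acylation should take place at the secondary C6 hydroxyl only, the tertiary C8 hydroxyl being too hindered under these conditions.

**Step 14**
Reactants: 22 keto acetate
Product: 23 prop-2-en-1-yl (2E)-5-[(1S,2S,4S,4aS,8aR)-4-acetoxy-2-hydroxy-2,5,5,8a-tetramethyldecahydronaphthalen-1-yl]-3-methylpent-2-enoate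
Conditions: allyl (diethoxyphosphoryl)acetate, NaH (slightly less than the phosphonate), THF, 0 → 50 °C
Reagents that add atoms: allyl (diethoxyphosphoryl)acetate, C=CCOC(=O)CP(=O)(OCC)OCC
Why: Horner–Wadsworth–Emmons olefination of the C13 methyl ketone with the stabilised phosphonate anion should give mainly the (E)-enoate (chain trans to the ester), the weakly basic anion sparing the acetate and not forming the C8 alkoxide that could add back to the enoate; the minor (Z)-isomer is removed by chromatography.

**Step 15**
Reactants: 23 allyl ester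
Product: 24 (2E)-5-[(1S,2S,4S,4aS,8aR)-4-(acetyloxy)-2-hydroxy-2,5,5,8a-tetramethyldecahydronaphthalen-1-yl]-3-methylpent-2-enoic acid (target; 5S,6S,8S,9S,10R in labdane numbering)
Conditions: Pd(PPh3)4 (cat., zerovalent palladium), morpholine, THF, rt; dilute citric acid wash
Reagents that add atoms: none
Why: Tsuji–Trost deallylation: zerovalent palladium ionises the allyl ester to a π-allyl complex that morpholine traps, releasing the acid under neutral conditions that keep the C6 acetate, the C8 alcohol and the (E)-alkene.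

**Compound list**
1 | β-cyclocitral | CC1=C(C=O)C(C)(C)CCC1 | starting material
2 | β-cyclogeraniol | CC1=C(CO)C(C)(C)CCC1 | intermediate
3 | 5-oxohexanoic acid | CC(=O)CCCC(=O)O | starting material
4 | 2-hydroxyethyl 4-(2-methyl-1,3-dioxolan-2-yl)butanoate | CC1(CCCC(=O)OCCO)OCCO1 | intermediate (not isolated)
5 | 4-(2-methyl-1,3-dioxolan-2-yl)butanoic acid | CC1(CCCC(=O)O)OCCO1 | intermediate
6 | β-cyclogeranyl 4-(2-methyl-1,3-dioxolan-2-yl)butanoate | CC1=C(COC(=O)CCCC2(C)OCCO2)C(C)(C)CCC1 | intermediate
7 | (Z)-O-(tert-butyldimethylsilyl) ketene acetal of 6 | CC1(CC/C=C(\O[Si](C)(C)C(C)(C)C)OCC2=C(C)CCCC2(C)C)OCCO1 | intermediate (not isolated)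
8 | tert-butyldimethylsilyl ester of racemic acid 9 | CC(C)(C)[Si](C)(C)OC(=O)[C@@H](CCC1(C)OCCO1)[C@]2(C)CCCC(C)(C)C2=C.CC(C)(C)[Si](C)(C)OC(=O)[C@H](CCC1(C)OCCO1)[C@@]2(C)CCCC(C)(C)C2=C | intermediate (not isolated)
9 | rac-(2S)-4-(2-methyl-1,3-dioxolan-2-yl)-2-[(1S)-1,3,3-trimethyl-2-methylidenecyclohexyl]butanoic acid | OC(=O)[C@@H](CCC1(C)OCCO1)[C@]2(C)CCCC(C)(C)C2=C.OC(=O)[C@H](CCC1(C)OCCO1)[C@@]2(C)CCCC(C)(C)C2=C | intermediate
10 | 1-phenylethylammonium salt of the (2S,1'S)-acid (the structures do not show the hand of the amine) | CC([NH3+])c1ccccc1.[O-]C(=O)[C@@H](CCC2(C)OCCO2)[C@]3(C)CCCC(C)(C)C3=C | intermediate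
11 | (2S)-4-(2-methyl-1,3-dioxolan-2-yl)-2-[(1S)-1,3,3-trimethyl-2-methylidenecyclohexyl]butanoic acid | OC(=O)[C@@H](CCC1(C)OCCO1)[C@]2(C)CCCC(C)(C)C2=C | intermediate (not isolated)
12 | (2S)-4-(2-methyl-1,3-dioxolan-2-yl)-2-[(1S)-1,3,3-trimethyl-2-methylidenecyclohexyl]butan-1-ol | OC[C@@H](CCC1(C)OCCO1)[C@]2(C)CCCC(C)(C)C2=C | intermediate
13 | bis(9-BBN) adduct of 12 (C6–B and O–B) | C(OB1C2CCCC1CCC2)[C@@H](CCC3(C)OCCO3)[C@]4(C)CCCC(C)(C)[C@@H]4CB5C6CCCC5CCC6 | intermediate (not isolated)
14 | (2S)-2-[(1S,2S)-2-(hydroxymethyl)-1,3,3-trimethylcyclohexyl]-4-(2-methyl-1,3-dioxolan-2-yl)butan-1-ol | OC[C@@H](CCC1(C)OCCO1)[C@]2(C)CCCC(C)(C)[C@@H]2CO | intermediate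
15 | (2S)-2-[(1S,2S)-2-formyl-1,3,3-trimethylcyclohexyl]-4-(2-methyl-1,3-dioxolan-2-yl)butanal | O=C[C@@H](CCC1(C)OCCO1)[C@]2(C)CCCC(C)(C)[C@@H]2C=O | intermediate
16 | (3S)-3-[(1S,2S)-2-(1-hydroxyethyl)-1,3,3-trimethylcyclohexyl]-5-(2-methyl-1,3-dioxolan-2-yl)pentan-2-ol, carbinol epimers | CC(O)[C@@H](CCC1(C)OCCO1)[C@]2(C)CCCC(C)(C)[C@@H]2C(C)O | intermediate
17 | (3S)-3-[(1S,2S)-2-acetyl-1,3,3-trimethylcyclohexyl]-5-(2-methyl-1,3-dioxolan-2-yl)pentan-2-one | CC(=O)[C@@H](CCC1(C)OCCO1)[C@]2(C)CCCC(C)(C)[C@@H]2C(C)=O | intermediate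
18 | lithium C6–C7 enolate of 17 | CC(=O)[C@@H](CCC1(C)OCCO1)[C@]2(C)CCCC(C)(C)[C@@H]2C(=C)O[Li] | intermediate (not isolated)
19 | (3S,4S,4aS,8aS)-3-hydroxy-3,4a,8,8-tetramethyl-4-[2-(2-methyl-1,3-dioxolan-2-yl)ethyl]octahydronaphthalen-1(2H)-one | O=C1C[C@](C)(O)[C@@H](CCC3(C)OCCO3)[C@]2(C)CCCC(C)(C)[C@H]12 | intermediate
20 | (1S,3S,4S,4aR,8aS)-3,4a,8,8-tetramethyl-4-[2-(2-methyl-1,3-dioxolan-2-yl)ethyl]decahydronaphthalene-1,3-diol | O[C@H]1C[C@](C)(O)[C@@H](CCC3(C)OCCO3)[C@]2(C)CCCC(C)(C)[C@H]12 | intermediate (not isolated)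
21 | 4-[(1S,2S,4S,4aS,8aR)-2,4-dihydroxy-2,5,5,8a-tetramethyldecahydronaphthalen-1-yl]butan-2-one | O[C@H]1C[C@](C)(O)[C@@H](CCC(C)=O)[C@]2(C)CCCC(C)(C)[C@H]12 | intermediate
22 | (1S,3S,4S,4aR,8aS)-3-hydroxy-3,4a,8,8-tetramethyl-4-(3-oxobutyl)decahydronaphthalen-1-yl acetate | CC(=O)O[C@H]1C[C@](C)(O)[C@@H](CCC(C)=O)[C@]2(C)CCCC(C)(C)[C@H]12 | intermediate
23 | allyl (2E)-5-[(1S,2S,4S,4aS,8aR)-4-acetoxy-2-hydroxy-2,5,5,8a-tetramethyldecahydronaphthalen-1-yl]-3-methylpent-2-enoate | CC(=O)O[C@H]1C[C@](C)(O)[C@@H](CC/C(C)=C/C(=O)OCC=C)[C@]2(C)CCCC(C)(C)[C@H]12 | intermediate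
24 | (2E)-5-[(1S,2S,4S,4aS,8aR)-4-(acetyloxy)-2-hydroxy-2,5,5,8a-tetramethyldecahydronaphthalen-1-yl]-3-methylpent-2-enoic acid | CC(=O)O[C@H]1C[C@](C)(O)[C@@H](CC/C(C)=C/C(=O)O)[C@]2(C)CCCC(C)(C)[C@H]12 | target

**Step count.** Total: 15 steps. Longest linear sequence: 14 steps (1 → 24 through steps 1 and 3–15; equally 3 → 24 through steps 2–15).

**Steps most likely to fail**

Step 7. The borane may add to the other face of the exocyclic alkene, or to both faces, because the two ring A chairs are close in energy; that would put the CH2OH arm trans to the C9 branch. A peracid should show the same facial preference, and a rearrangement with inversion then turns it into the wanted configuration. Setting out from alcohol 12, silylation (t-BuPh2SiCl, imidazole) would give the silyl ether F1, and mCPBA/NaHCO3 the spiro-epoxide F2 with oxygen on the face of the C9 branch. BF3·OEt2 at −78 °C (Meinwald rearrangement, hydride shifting to C5 anti to the breaking C–O bond so that the formyl carbon takes the place the oxygen held) would give the aldehyde F3. NaBH4 would give the alcohol F4, and Bu4NF would remove the silyl group, coming back to the route at diol 14.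

Step 11. Ring closure may give poor facial selectivity at C8, or the ketol may lose water or epimerise at C5 through enolisation of the product before the quench. The fallback sets C8 by reagent approach instead of by the aldol transition state. Setting out from diketone 17, the aldol is run as before and the crude ketol mixture is dehydrated (DBU, toluene, 80 °C, E1cB) to the ring B enone F5. Nucleophilic epoxidation (t-BuOOH, DBU; Weitz–Scheffer type), expected from the face away from the C9 chain, would give the epoxy ketone F6. SmI2 in THF/MeOH at −90 °C would cleave the Cα–O bond and return the route to ketol 19.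

Step 5. The diastereomeric salts may not crystallise, or may not differ enough in solubility to give enantiopure material. The fallback uses covalent diastereomers separated by chromatography. Setting out from racemic acid 9, esterification with methyl (S)-mandelate (EDC, DMAP, CH2Cl2) would give the wanted mandelate ester F7 and the unwanted mandelate ester F8. After separation on silica, LiAlH4 would reduce F7 directly to alcohol 12, where the route is rejoined.

**Further compounds**
F1 | step 7 | tert-butyldiphenylsilyl ether of alcohol 12 | CC(C)(C)[Si](OC[C@@H](CCC1(C)OCCO1)[C@]2(C)CCCC(C)(C)C2=C)(c3ccccc3)c4ccccc4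
F2 | step 7 | spiro-epoxide of F1, oxygen on the face of the C9 branch | CC(C)(C)[Si](OC[C@@H](CCC1(C)OCCO1)[C@]2(C)CCCC(C)(C)[C@@]25CO5)(c3ccccc3)c4ccccc4
F3 | step 7 | C5 carbaldehyde, formyl cis to the C9 branch, silyl ether | CC(C)(C)[Si](OC[C@@H](CCC1(C)OCCO1)[C@]2(C)CCCC(C)(C)[C@@H]2C=O)(c3ccccc3)c4ccccc4
F4 | step 7 | mono-silyl ether of diol 14 | CC(C)(C)[Si](OC[C@@H](CCC1(C)OCCO1)[C@]2(C)CCCC(C)(C)[C@@H]2CO)(c3ccccc3)c4ccccc4
F5 | step 11 | ring B enone (C7=C8, C6 ketone), cis-fused | O=C1C=C(C)[C@@H](CCC3(C)OCCO3)[C@]2(C)CCCC(C)(C)[C@H]12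
F6 | step 11 | 7,8-epoxy 6-ketone, oxygen trans to the C9 chain | O=C1[C@@H]4O[C@]4(C)[C@@H](CCC3(C)OCCO3)[C@]2(C)CCCC(C)(C)[C@H]12
F7 | step 5 | methyl (S)-mandelate ester of the (2S,1'S)-acid | COC(=O)[C@@H](OC(=O)[C@@H](CCC1(C)OCCO1)[C@]2(C)CCCC(C)(C)C2=C)c3ccccc3
F8 | step 5 | methyl (S)-mandelate ester of the (2R,1'R)-acid | COC(=O)[C@@H](OC(=O)[C@H](CCC1(C)OCCO1)[C@@]2(C)CCCC(C)(C)C2=C)c3ccccc3
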